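**Retrosynthetic overview**

1. The target is (2S)-naringenin carrying a (2R)-1-methylpiperidin-2-yl group on C6; the last operations are N-methylation and removal of three O-benzyl groups.
2. Ring C (O1, C2, C3, C4, C4a, C8a) is closed last, in a one-flask Knoevenagel condensation / catalytic enantioselective oxa-Michael addition / decarboxylation that joins a ring A β-keto ester to 4-(benzyloxy)benzaldehyde (C2=C3 first, then O1–C2).
3. Enabling feature: in ring A the C5 and C7 oxygens flank the piperidinyl carbon C6 symmetrically, so the phenol with free O1–H para to C6 has two equivalent ortho carbons (C4a ≡ C8). Ortho-formylation therefore gives one aldehyde, in which O1 is the only free phenol next to the future C4, and the temporary tert-butyl ester on C3 makes C2 electrophilic.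
4. The C4–C3 unit comes from tert-butyl acetate; the piperidine ring comes from a 2,6-dioxygenated aryl Grignard reagent, an (R)-N-sulfinyl imine of 5-chloropentanal and an N-alkylative closure.
5. Order of ring formation: rings A and B are bought, the piperidine ring is closed in step 4, ring C in step 10.

Key step: step 10

Assumption: the sense of induction of the cinchona thiourea is taken by analogy with cyclisations of simpler 2'-hydroxyaryl alkylidene β-keto esters (quinidine-derived catalyst for 2S); if the opposite sense is found, the pseudoenantiomeric quinine-derived catalyst is used with no other change.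

**Route**

Step 1
Reactants: 1 3,5-bis(benzyloxy)phenol
Product: 2 {[3,5-bis(benzyloxy)phenyl]oxy}triisopropylsilane
Conditions: TIPSCl, imidazole, DMF, rt
Reagents that add atoms: triisopropylsilyl chloride, CC(C)[Si](Cl)(C(C)C)C(C)C
Why: Silylation of the only free phenol should give a bulky, non-coordinating ether that masks the future O1 and keeps the later metalation away from its ortho carbons.

Step 2
Reactants: 3 5-chloropentanal; 4 (R)-2-methylpropane-2-sulfinamide
Product: 5 (R)-N-[(1E)-5-chloropentylidene]-2-methylpropane-2-sulfinamide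
Conditions: CuSO4 (anhydrous), CH2Cl2, rt
Reagents that add atoms: none
Why: Dehydrative condensation of an aldehyde with tert-butanesulfinamide should give the (E)-N-sulfinyl aldimine, with no new stereocentre.

Step 3
Reactants: 2 {[3,5-bis(benzyloxy)phenyl]oxy}triisopropylsilane; 5 (R)-N-[(1E)-5-chloropentylidene]-2-methylpropane-2-sulfinamide
Product: 8 (R)-N-[(1R)-1-{2,6-bis(benzyloxy)-4-[(triisopropylsilyl)oxy]phenyl}-5-chloropentyl]-2-methylpropane-2-sulfinamide, via aryllithium 6 (not isolated), via arylmagnesium bromide 7 (not isolated)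
Conditions: n-BuLi, Et2O, 0 °C → rt; MgBr2·OEt2, 0 °C; then 5, toluene, −78 °C → rt; H2O
Reagents that add atoms: none
Why: Directed ortho-lithiation between the two benzyloxy groups, Li→Mg exchange and 1,2-addition of the aryl Grignard reagent to the N-tert-butanesulfinyl aldimine through the six-membered Mg–O=S chelate should deliver the aryl group to the Si face of the (R)-sulfinyl imine and so set the (R) centre at carbon; the minor diastereomer is removed by chromatography.

Step 4
Reactants: 8 (R)-N-[(1R)-1-{2,6-bis(benzyloxy)-4-[(triisopropylsilyl)oxy]phenyl}-5-chloropentyl]-2-methylpropane-2-sulfinamide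
Product: 9 (2R)-2-{2,6-bis(benzyloxy)-4-[(triisopropylsilyl)oxy]phenyl}-1-[(R)-tert-butylsulfinyl]piperidine
Conditions: NaH, DMF, 0 °C → rt
Reagents that add atoms: none
Why: Intramolecular N-alkylation (6-exo-tet) of the sulfinamide anion on the primary chloride should close the piperidine ring without touching the benzylic stereocentre.

Step 5
Reactants: 9 (2R)-2-{2,6-bis(benzyloxy)-4-[(triisopropylsilyl)oxy]phenyl}-1-[(R)-tert-butylsulfinyl]piperidine
Product: 11 tert-butyl (2R)-2-{2,6-bis(benzyloxy)-4-[(triisopropylsilyl)oxy]phenyl}piperidine-1-carboxylate, via piperidine hydrochloride 10 (not isolated)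
Conditions: HCl (dioxane), MeOH, 0 °C; evaporate; then Boc2O, Et3N, CH2Cl2, rt
Reagents that add atoms: di-tert-butyl dicarbonate, CC(C)(C)OC(=O)OC(=O)OC(C)(C)C
Why: Acidic methanolysis of the N–S bond followed by carbamate formation should exchange the auxiliary for a Boc group, which keeps the nitrogen non-basic for the organocatalytic key step.

Step 6
Reactants: 11 tert-butyl (2R)-2-{2,6-bis(benzyloxy)-4-[(triisopropylsilyl)oxy]phenyl}piperidine-1-carboxylate
Product: 12 tert-butyl (2R)-2-[2,6-bis(benzyloxy)-4-hydroxyphenyl]piperidine-1-carboxylate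
Conditions: Bu4NF, THF, 0 °C
Reagents that add atoms: none
Why: Fluoride-induced cleavage of the aryl silyl ether should free the O1 phenol, which lies para to the piperidinyl carbon so that its two ortho carbons are equivalent.

Step 7
Reactants: 12 tert-butyl (2R)-2-[2,6-bis(benzyloxy)-4-hydroxyphenyl]piperidine-1-carboxylate
Product: 14 tert-butyl (2R)-2-[2,6-bis(benzyloxy)-3-formyl-4-hydroxyphenyl]piperidine-1-carboxylate, via salicyl alcohol 13 (not isolated)
Conditions: MgCl2, Et3N, (CH2O)n, MeCN, reflux; aq. citric acid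
Reagents that add atoms: formaldehyde (as paraformaldehyde), C=O
Why: Magnesium phenoxide-directed ortho-formylation (ortho-hydroxymethylation, then hydride transfer from the magnesium benzyl alkoxide to a second formaldehyde) should give a single aldehyde because both ortho carbons of 12 are equivalent.

Step 8
Reactants: 14 tert-butyl (2R)-2-[2,6-bis(benzyloxy)-3-formyl-4-hydroxyphenyl]piperidine-1-carboxylate; 15 tert-butyl acetate
Product: 17 tert-butyl (2R)-2-[2,6-bis(benzyloxy)-3-(3-tert-butoxy-1-hydroxy-3-oxopropyl)-4-hydroxyphenyl]piperidine-1-carboxylate, via lithium enolate 16 (not isolated)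
Conditions: LiN(i-Pr)2 (3.2 equiv), 15 (3.3 equiv), THF, −78 °C; then 14, −78 °C; aq. NH4Cl; used crude
Reagents that add atoms: none
Why: Aldol addition of the ester enolate to the aldehyde (one equivalent of enolate is spent on the phenol) should install C3 and the ester carbon; the new carbinol centre forms as a mixture and is removed in step 9.

Step 9
Reactants: 17 tert-butyl (2R)-2-[2,6-bis(benzyloxy)-3-(3-tert-butoxy-1-hydroxy-3-oxopropyl)-4-hydroxyphenyl]piperidine-1-carboxylate
Product: 18 tert-butyl (2R)-2-[2,6-bis(benzyloxy)-3-(3-tert-butoxy-3-oxopropanoyl)-4-hydroxyphenyl]piperidine-1-carboxylate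
Conditions: MnO2 (activated), CH2Cl2, rt
Reagents that add atoms: none
Why: MnO2 oxidation of the benzylic alcohol should give the aryl β-keto ester (C4=O) without touching the phenol, the carbamate or the benzyl ethers.

Step 10
Reactants: 18 tert-butyl (2R)-2-[2,6-bis(benzyloxy)-3-(3-tert-butoxy-3-oxopropanoyl)-4-hydroxyphenyl]piperidine-1-carboxylate; 19 4-(benzyloxy)benzaldehyde
Product: 23 (2S)-5,7-bis(benzyloxy)-2-[4-(benzyloxy)phenyl]-6-[(2R)-piperidin-2-yl]chroman-4-one, via alkylidene β-keto ester 20 (not isolated), via flavanone-3-carboxylate 21 (not isolated), via β-keto acid 22 (not isolated)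
Conditions: 19 (1.05 equiv), piperidine (5 mol%), AcOH (5 mol%), 4 Å MS, toluene, rt; then −25 °C, 1-[3,5-bis(trifluoromethyl)phenyl]-3-(9-deoxy-epi-quinidin-9-yl)thiourea (20 mol%); then CF3CO2H, −25 → 40 °C; aq. NaHCO3
Reagents that add atoms: none
Why: Stage one is a Knoevenagel condensation that joins the ring B aldehyde to C3 and gives alkylidene 20, whose C2=C3 bond is doubly activated by C4=O and the temporary tert-butyl ester on C3. In stage two the thiourea of the cinchona catalyst binds this 1,3-dicarbonyl while its quinuclidine nitrogen deprotonates O1–H, so that O1 adds to C2 in a 6-endo-trig oxa-Michael closure of ring C; the closest known reaction type is the bifunctional thiourea-catalysed cyclisation of 2'-hydroxyaryl alkylidene β-keto esters to flavanones with acid-induced decarboxylation in the same flask. The new C2 stereocentre is set by the catalyst, because the (R)-piperidine centre on C6 is too remote to bias it, and the quinidine-derived pseudoenantiomer is chosen for 2S. Regioselectivity needs no control in this step: the C5 oxygen is a benzyl ether and O1 is the only free phenol, a consequence of the symmetry used in step 7. Stage three (CF3CO2H) cleaves the tert-butyl ester and the N-Boc group, and β-keto acid 22 loses CO2, which removes the activating group and the labile C3 stereocentre. Uncatalysed cyclisation should be held back by the low temperature, the low loading of the achiral ammonium acetate and the O1–H···O=C4 hydrogen bond.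

Step 11
Reactants: 23 (2S)-5,7-bis(benzyloxy)-2-[4-(benzyloxy)phenyl]-6-[(2R)-piperidin-2-yl]chroman-4-one
Product: 25 (2S)-5,7-bis(benzyloxy)-2-[4-(benzyloxy)phenyl]-6-[(2R)-1-methylpiperidin-2-yl]chroman-4-one, via iminium ion 24 (not isolated)
Conditions: 37% aq. CH2O, NaBH(OAc)3, AcOH, ClCH2CH2Cl, rt
Reagents that add atoms: formaldehyde, C=O
Why: Reductive amination should methylate the secondary amine while the hindered, electron-rich aryl ketone C4=O and the benzyl-protected phenols stay inert, and no stereocentre is touched.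

Step 12
Reactants: 25 (2S)-5,7-bis(benzyloxy)-2-[4-(benzyloxy)phenyl]-6-[(2R)-1-methylpiperidin-2-yl]chroman-4-one
Product: 26 (2S)-5,7-dihydroxy-2-(4-hydroxyphenyl)-6-[(2R)-1-methylpiperidin-2-yl]chroman-4-one
Conditions: H2 (1 atm), 10% Pd/C, EtOAc–MeOH, rt; filtration and evaporation without base
Reagents that add atoms: none
Why: Catalytic hydrogenolysis of the three aryl benzyl ethers under neutral conditions should free the C5, C7 and C4' phenols and leave both stereocentres untouched, and base is avoided in the work-up so that the flavanone does not ring-open.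

**Compound list**

1 | 3,5-bis(benzyloxy)phenol | Oc1cc(OCc2ccccc2)cc(OCc2ccccc2)c1 | starting material
2 | {[3,5-bis(benzyloxy)phenyl]oxy}triisopropylsilane | CC(C)[Si](C(C)C)(C(C)C)Oc1cc(OCc2ccccc2)cc(OCc2ccccc2)c1 | intermediate
3 | 5-chloropentanal | O=CCCCCCl | starting material
4 | (R)-2-methylpropane-2-sulfinamide | CC(C)(C)[S@@](=O)N | starting material
5 | (R)-N-[(1E)-5-chloropentylidene]-2-methylpropane-2-sulfinamide | CC(C)(C)[S@@](=O)/N=C/CCCCCl | intermediate
6 | {2,6-bis(benzyloxy)-4-[(triisopropylsilyl)oxy]phenyl}lithium | [Li]c1c(OCc2ccccc2)cc(O[Si](C(C)C)(C(C)C)C(C)C)cc1OCc1ccccc1 | intermediate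
7 | {2,6-bis(benzyloxy)-4-[(triisopropylsilyl)oxy]phenyl}magnesium bromide | Br[Mg]c1c(OCc2ccccc2)cc(O[Si](C(C)C)(C(C)C)C(C)C)cc1OCc1ccccc1 | intermediate
8 | (R)-N-[(1R)-1-{2,6-bis(benzyloxy)-4-[(triisopropylsilyl)oxy]phenyl}-5-chloropentyl]-2-methylpropane-2-sulfinamide | ClCCCC[C@@H](N[S@](=O)C(C)(C)C)c1c(OCc2ccccc2)cc(O[Si](C(C)C)(C(C)C)C(C)C)cc1OCc1ccccc1 | intermediate
9 | (2R)-2-{2,6-bis(benzyloxy)-4-[(triisopropylsilyl)oxy]phenyl}-1-[(R)-tert-butylsulfinyl]piperidine | CC(C)(C)[S@@](=O)N1CCCC[C@@H]1c1c(OCc2ccccc2)cc(O[Si](C(C)C)(C(C)C)C(C)C)cc1OCc1ccccc1 | intermediate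
10 | (2R)-2-{2,6-bis(benzyloxy)-4-[(triisopropylsilyl)oxy]phenyl}piperidine hydrochloride | Cl.N1CCCC[C@@H]1c1c(OCc2ccccc2)cc(O[Si](C(C)C)(C(C)C)C(C)C)cc1OCc1ccccc1 | intermediate
11 | tert-butyl (2R)-2-{2,6-bis(benzyloxy)-4-[(triisopropylsilyl)oxy]phenyl}piperidine-1-carboxylate | CC(C)(C)OC(=O)N1CCCC[C@@H]1c1c(OCc2ccccc2)cc(O[Si](C(C)C)(C(C)C)C(C)C)cc1OCc1ccccc1 | intermediate
12 | tert-butyl (2R)-2-[2,6-bis(benzyloxy)-4-hydroxyphenyl]piperidine-1-carboxylate | CC(C)(C)OC(=O)N1CCCC[C@@H]1c1c(OCc2ccccc2)cc(O)cc1OCc1ccccc1 | intermediate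
13 | tert-butyl (2R)-2-[2,6-bis(benzyloxy)-4-hydroxy-3-(hydroxymethyl)phenyl]piperidine-1-carboxylate | CC(C)(C)OC(=O)N1CCCC[C@@H]1c1c(OCc2ccccc2)cc(O)c(CO)c1OCc1ccccc1 | intermediate
14 | tert-butyl (2R)-2-[2,6-bis(benzyloxy)-3-formyl-4-hydroxyphenyl]piperidine-1-carboxylate | CC(C)(C)OC(=O)N1CCCC[C@@H]1c1c(OCc2ccccc2)cc(O)c(C=O)c1OCc1ccccc1 | intermediate
15 | tert-butyl acetate | CC(=O)OC(C)(C)C | starting material
16 | lithium 1-tert-butoxyethen-1-olate (lithium enolate of tert-butyl acetate) | C=C(O[Li])OC(C)(C)C | intermediate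
17 | tert-butyl (2R)-2-[2,6-bis(benzyloxy)-3-(3-tert-butoxy-1-hydroxy-3-oxopropyl)-4-hydroxyphenyl]piperidine-1-carboxylate (mixture at the carbinol carbon) | CC(C)(C)OC(=O)N1CCCC[C@@H]1c1c(OCc2ccccc2)cc(O)c(C(O)CC(=O)OC(C)(C)C)c1OCc1ccccc1 | intermediate
18 | tert-butyl (2R)-2-[2,6-bis(benzyloxy)-3-(3-tert-butoxy-3-oxopropanoyl)-4-hydroxyphenyl]piperidine-1-carboxylate | CC(C)(C)OC(=O)N1CCCC[C@@H]1c1c(OCc2ccccc2)cc(O)c(C(=O)CC(=O)OC(C)(C)C)c1OCc1ccccc1 | intermediate
19 | 4-(benzyloxy)benzaldehyde | O=Cc1ccc(OCc2ccccc2)cc1 | starting material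
20 | tert-butyl (2R)-2-[2,6-bis(benzyloxy)-3-{3-[4-(benzyloxy)phenyl]-2-(tert-butoxycarbonyl)prop-2-enoyl}-4-hydroxyphenyl]piperidine-1-carboxylate (alkene isomer mixture) | CC(C)(C)OC(=O)N1CCCC[C@@H]1c1c(OCc2ccccc2)cc(O)c(C(=O)C(=Cc2ccc(OCc3ccccc3)cc2)C(=O)OC(C)(C)C)c1OCc1ccccc1 | intermediate
21 | tert-butyl (2S)-5,7-bis(benzyloxy)-2-[4-(benzyloxy)phenyl]-6-[(2R)-1-(tert-butoxycarbonyl)piperidin-2-yl]-4-oxochromane-3-carboxylate (C3 not defined) | CC(C)(C)OC(=O)N1CCCC[C@@H]1c1c(OCc3ccccc3)cc2c(c1OCc1ccccc1)C(=O)C(C(=O)OC(C)(C)C)[C@@H](c1ccc(OCc3ccccc3)cc1)O2 | intermediate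
22 | (2S)-5,7-bis(benzyloxy)-2-[4-(benzyloxy)phenyl]-4-oxo-6-[(2R)-piperidin-2-yl]chromane-3-carboxylic acid (C3 not defined) | N1CCCC[C@@H]1c1c(OCc3ccccc3)cc2c(c1OCc1ccccc1)C(=O)C(C(=O)O)[C@@H](c1ccc(OCc3ccccc3)cc1)O2 | intermediate
23 | (2S)-5,7-bis(benzyloxy)-2-[4-(benzyloxy)phenyl]-6-[(2R)-piperidin-2-yl]chroman-4-one | N1CCCC[C@@H]1c1c(OCc3ccccc3)cc2c(c1OCc1ccccc1)C(=O)C[C@@H](c1ccc(OCc3ccccc3)cc1)O2 | intermediate
24 | (2R)-2-{(2S)-5,7-bis(benzyloxy)-2-[4-(benzyloxy)phenyl]-4-oxochroman-6-yl}-1-methylidenepiperidin-1-ium | C=[N+]1CCCC[C@@H]1c1c(OCc3ccccc3)cc2c(c1OCc1ccccc1)C(=O)C[C@@H](c1ccc(OCc3ccccc3)cc1)O2 | intermediate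
25 | (2S)-5,7-bis(benzyloxy)-2-[4-(benzyloxy)phenyl]-6-[(2R)-1-methylpiperidin-2-yl]chroman-4-one | CN1CCCC[C@@H]1c1c(OCc3ccccc3)cc2c(c1OCc1ccccc1)C(=O)C[C@@H](c1ccc(OCc3ccccc3)cc1)O2 | intermediate
26 | (2S)-5,7-dihydroxy-2-(4-hydroxyphenyl)-6-[(2R)-1-methylpiperidin-2-yl]chroman-4-one | CN1CCCC[C@@H]1c1c(O)cc2c(c1O)C(=O)C[C@@H](c1ccc(O)cc1)O2 | target

**Step count and risks**

Total steps: 12. Longest linear sequence: 11 steps (steps 1 and 3–12 from compound 1; step 2 is a one-step side branch).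

Steps most likely to fail:

1. Step 10. Uncatalysed cyclisation of the alkylidene during the condensation stage, or inhibition of the thiourea by carried-over acetate, would erode the enantioselectivity at C2. The fallback uses known chemistry (chromone formation from an enaminone, then palladium-catalysed asymmetric conjugate addition of an arylboronic acid to the chromone) and sets out from aldehyde 14. MeMgBr (THF, 0 °C) should give tert-butyl (2R)-2-[2,6-bis(benzyloxy)-4-hydroxy-3-(1-hydroxyethyl)phenyl]piperidine-1-carboxylate F1. MnO2 should oxidise it to tert-butyl (2R)-2-[3-acetyl-2,6-bis(benzyloxy)-4-hydroxyphenyl]piperidine-1-carboxylate F2. Me2NCH(OMe)2 (toluene, 90 °C) should give tert-butyl (2R)-2-{2,6-bis(benzyloxy)-3-[(2E)-3-(dimethylamino)prop-2-enoyl]-4-hydroxyphenyl}piperidine-1-carboxylate F3. Catalytic TsOH (CH2Cl2, rt) should close ring C with loss of dimethylamine to give tert-butyl (2R)-2-[5,7-bis(benzyloxy)-4-oxo-4H-chromen-6-yl]piperidine-1-carboxylate F4. Pd(OCOCF3)2 with t-BuPyOx (the enantiomer that gives 2S), 4-(benzyloxy)phenylboronic acid, NH4PF6 and H2O in ClCH2CH2Cl at 60 °C should give tert-butyl (2R)-2-{(2S)-5,7-bis(benzyloxy)-2-[4-(benzyloxy)phenyl]-4-oxochroman-6-yl}piperidine-1-carboxylate F5. CF3CO2H then removes the Boc group, and the fallback comes back to the route at compound 23.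

2. Step 3. The hindered, basic aryl Grignard reagent may deprotonate the enolisable sulfinyl imine at the α-carbon, or facial selectivity may be poor if ether competes for magnesium. The fallback reverses the polarity and sets out from aryllithium 6. DMF should give 2,6-bis(benzyloxy)-4-[(triisopropylsilyl)oxy]benzaldehyde F6. (S)-2-Methylpropane-2-sulfinamide with Ti(OEt)4 (THF, 60 °C) should give the non-enolisable (S)-N-[(E)-{2,6-bis(benzyloxy)-4-[(triisopropylsilyl)oxy]phenyl}methylidene]-2-methylpropane-2-sulfinamide F7. Cl(CH2)4MgBr (CH2Cl2, −48 °C) should add by the same chelate model to give (S)-N-[(1R)-1-{2,6-bis(benzyloxy)-4-[(triisopropylsilyl)oxy]phenyl}-5-chloropentyl]-2-methylpropane-2-sulfinamide F8. NaH in DMF should close the ring to (2R)-2-{2,6-bis(benzyloxy)-4-[(triisopropylsilyl)oxy]phenyl}-1-[(S)-tert-butylsulfinyl]piperidine F9. HCl/MeOH followed by Boc2O/Et3N then brings the fallback back to the route at compound 11.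

3. Step 12. Over-reduction may occur during hydrogenolysis: cleavage of the benzylic C–N bond of the piperidine or of the benzylic C2–O1 bond, or reduction of C4=O. The fallback is a non-reductive debenzylation: compound 25 is treated with BCl3 and pentamethylbenzene (CH2Cl2, −78 °C), a Lewis-acid ether cleavage with a cation scavenger, and goes directly to compound 26; it makes no new compound (F0).

**Further compounds**

F1 | step 10 | tert-butyl (2R)-2-[2,6-bis(benzyloxy)-4-hydroxy-3-(1-hydroxyethyl)phenyl]piperidine-1-carboxylate | CC(C)(C)OC(=O)N1CCCC[C@@H]1c1c(OCc2ccccc2)cc(O)c(C(C)O)c1OCc1ccccc1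
F2 | step 10 | tert-butyl (2R)-2-[3-acetyl-2,6-bis(benzyloxy)-4-hydroxyphenyl]piperidine-1-carboxylate | CC(C)(C)OC(=O)N1CCCC[C@@H]1c1c(OCc2ccccc2)cc(O)c(C(C)=O)c1OCc1ccccc1
F3 | step 10 | tert-butyl (2R)-2-{2,6-bis(benzyloxy)-3-[(2E)-3-(dimethylamino)prop-2-enoyl]-4-hydroxyphenyl}piperidine-1-carboxylate | CC(C)(C)OC(=O)N1CCCC[C@@H]1c1c(OCc2ccccc2)cc(O)c(C(=O)/C=C/N(C)C)c1OCc1ccccc1
F4 | step 10 | tert-butyl (2R)-2-[5,7-bis(benzyloxy)-4-oxo-4H-chromen-6-yl]piperidine-1-carboxylate | CC(C)(C)OC(=O)N1CCCC[C@@H]1c1c(OCc3ccccc3)cc2c(c1OCc1ccccc1)C(=O)C=CO2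
F5 | step 10 | tert-butyl (2R)-2-{(2S)-5,7-bis(benzyloxy)-2-[4-(benzyloxy)phenyl]-4-oxochroman-6-yl}piperidine-1-carboxylate | CC(C)(C)OC(=O)N1CCCC[C@@H]1c1c(OCc3ccccc3)cc2c(c1OCc1ccccc1)C(=O)C[C@@H](c1ccc(OCc3ccccc3)cc1)O2
F6 | step 3 | 2,6-bis(benzyloxy)-4-[(triisopropylsilyl)oxy]benzaldehyde | O=Cc1c(OCc2ccccc2)cc(O[Si](C(C)C)(C(C)C)C(C)C)cc1OCc1ccccc1
F7 | step 3 | (S)-N-[(E)-{2,6-bis(benzyloxy)-4-[(triisopropylsilyl)oxy]phenyl}methylidene]-2-methylpropane-2-sulfinamide | CC(C)(C)[S@](=O)/N=C/c1c(OCc2ccccc2)cc(O[Si](C(C)C)(C(C)C)C(C)C)cc1OCc1ccccc1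
F8 | step 3 | (S)-N-[(1R)-1-{2,6-bis(benzyloxy)-4-[(triisopropylsilyl)oxy]phenyl}-5-chloropentyl]-2-methylpropane-2-sulfinamide | ClCCCC[C@@H](N[S@@](=O)C(C)(C)C)c1c(OCc2ccccc2)cc(O[Si](C(C)C)(C(C)C)C(C)C)cc1OCc1ccccc1
F9 | step 3 | (2R)-2-{2,6-bis(benzyloxy)-4-[(triisopropylsilyl)oxy]phenyl}-1-[(S)-tert-butylsulfinyl]piperidine | CC(C)(C)[S@](=O)N1CCCC[C@@H]1c1c(OCc2ccccc2)cc(O[Si](C(C)C)(C(C)C)C(C)C)cc1OCc1ccccc1
F0 | step 12 | none | none
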